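**Retrosynthetic overview**
1. Target 28 ⇐ 26 ⇐ 25 ⇐ 24: angeloylation, acetylation and desilylation on the finished tricycle.
2. 24 ⇐ acyclic bromo-enal 21: one chromium-mediated intramolecular 2-(methoxycarbonyl)allylation/lactonisation makes the C6–C7 and O6–C12 bonds, closing the ten-membered carbocycle and the α-methylene-γ-lactone together and setting C6 and C7.
3. 21 ⇐ dialdehyde 17 + methyl acrylate 18 (Morita–Baylis–Hillman, SN2′ bromination); 17 ⇐ furanone 14 (silylation, oxidative desilylation).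
4. 14 ⇐ lactone 11 + enyne 5: acetylide addition (C1–C2) and cyclisation of the γ-hydroxy ynone (O–C3) build the furanone first.
5. 11 ⇐ (S)-γ-hydroxymethyl-γ-butyrolactone 6 (C8 from the chiral pool, C10 by enolate methylation/hydroxylation); 5 ⇐ but-2-yne-1,4-diol 1 (alkene geometry by trans-hydroalumination/iodination). Ring order: furanone, then carbocycle and lactone in one step.

Assumption: the target is the enantiomer written in the SMILES, (4Z,6R,7R,8S,10R). Atom labels are germacrane numbers: C1 ketone, C2=C3 furanone alkene, C4=C5, C6 lactone carbinol, C7, C8 ester carbinol, C9, C10 quaternary carbon, C11=C13 methylene, C12 lactone carbonyl, C14 methyl, C15 CH2O.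

**Step 1**
Reactants: 1 but-2-yne-1,4-diol
Product: 2 4-[(tert-butyldimethylsilyl)oxy]but-2-yn-1-ol
Conditions: 1 (4 equiv), TBSCl (1 equiv), imidazole, THF, 0 °C → rt
Reagents that add atoms: tert-butyldimethylsilyl chloride, CC(C)(C)[Si](C)(C)Cl
Why: Statistical O-silylation with the cheap diol in fourfold excess gives the monosilyl ether as the only significant silylated product; no stereocentre is involved.

**Step 2**
Reactants: 2 4-[(tert-butyldimethylsilyl)oxy]but-2-yn-1-ol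
Product: 4 (Z)-4-[(tert-butyldimethylsilyl)oxy]-3-iodobut-2-en-1-ol, via cyclic vinylalanate 3 (not isolated)
Conditions: NaAlH2(OCH2CH2OMe)2 (1.5 equiv), THF, 0 °C; then I2 (1.5 equiv), −78 → 0 °C; aq Na2S2O3
Reagents that add atoms: iodine, II
Why: Hydroxyl-directed trans-hydroalumination delivers hydride to the alkyne carbon next to the carbinol (C5) and aluminium to the distal one (C4) in a five-membered oxa-aluminacycle, and iodinolysis with retention gives the iodide with iodine cis to the CH2OH carbon, which is the C4=C5 geometry of the target.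

**Step 3**
Reactants: 4 (Z)-4-[(tert-butyldimethylsilyl)oxy]-3-iodobut-2-en-1-ol
Product: 5 (E)-3-{[(tert-butyldimethylsilyl)oxy]methyl}pent-2-en-4-yn-1-ol
Conditions: HC≡CMgBr (3 equiv), ZnBr2 (3 equiv), THF, 0 °C; then 4, Pd(PPh3)4 (5 mol %), THF, rt
Reagents that add atoms: ethynylmagnesium bromide, C#C[Mg]Br
Why: Negishi alkynylation (oxidative addition of the C–I bond to zerovalent palladium, transmetallation from ethynylzinc bromide, reductive elimination) proceeds with retention of alkene geometry and tolerates the zinc alkoxide; the descriptor changes to E only because ethynyl ranks below CH2OSi.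

**Step 4**
Reactants: 6 (S)-5-(hydroxymethyl)dihydrofuran-2(3H)-one
Product: 7 (S)-5-{[(triethylsilyl)oxy]methyl}dihydrofuran-2(3H)-one
Conditions: Et3SiCl, imidazole, CH2Cl2, 0 °C
Reagents that add atoms: chlorotriethylsilane, CC[Si](CC)(CC)Cl
Why: Routine silylation of the primary alcohol; the stereocentre (C8 of the target, from L-glutamic acid) is not touched.

**Step 5**
Reactants: 7 (S)-5-{[(triethylsilyl)oxy]methyl}dihydrofuran-2(3H)-one
Product: 9 (3R,5S)-3-methyl-5-{[(triethylsilyl)oxy]methyl}dihydrofuran-2(3H)-one, via lithium enolate 8 (not isolated)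
Conditions: LiN(iPr)2 (1.1 equiv), THF, −78 °C; MeI (1.5 equiv), −78 → −40 °C
Reagents that add atoms: iodomethane, CI
Why: Lactone enolate alkylation places methyl mainly anti to the C5 side chain, and because C3 is re-enolised in step 6 both C3 epimers are carried forward and the ratio does not matter.

**Step 6**
Reactants: 9 (3R,5S)-3-methyl-5-{[(triethylsilyl)oxy]methyl}dihydrofuran-2(3H)-one
Product: 11 (3R,5S)-3-hydroxy-3-methyl-5-{[(triethylsilyl)oxy]methyl}dihydrofuran-2(3H)-one, via potassium enolate 10 (not isolated)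
Conditions: KN(SiMe3)2 (1.2 equiv), THF, −78 °C; 3-phenyl-2-(phenylsulfonyl)oxaziridine (1.4 equiv), −78 °C; aq NH4Cl
Reagents that add atoms: 3-phenyl-2-(phenylsulfonyl)oxaziridine, O=S(=O)(c1ccccc1)N1OC1c1ccccc1
Why: Davis enolate hydroxylation delivers oxygen to the face of the tetrasubstituted enolate anti to the CH2OSiEt3 group, setting the tertiary carbinol (C10 of the target) as 3R with OH trans to the side chain.

**Step 7**
Reactants: 11 (3R,5S)-3-hydroxy-3-methyl-5-{[(triethylsilyl)oxy]methyl}dihydrofuran-2(3H)-one, 5 (E)-3-{[(tert-butyldimethylsilyl)oxy]methyl}pent-2-en-4-yn-1-ol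
Product: 14 (R)-5-{(Z)-1-[(tert-butyldimethylsilyl)oxy]-4-hydroxybut-2-en-2-yl}-2-{(S)-2-hydroxy-3-[(triethylsilyl)oxy]propyl}-2-methylfuran-3(2H)-one, via dilithiated enynol 12 (not isolated), via hydroxy ynone 13 (not isolated)
Conditions: 5 (1.3 equiv), n-BuLi (2.6 equiv), THF, −78 °C; add to 11 + LiN(SiMe3)2 (1.0 equiv), THF, −78 → −20 °C; AcOH; then Et2NH (5 equiv), EtOH, rt
Reagents that add atoms: none
Why: Acetylide addition to the lactone carbonyl gives the γ-hydroxy ynone (the ring oxygen is released as the C8 hydroxyl), and diethylamine then adds to the ynone and is displaced by the tertiary hydroxyl in a five-membered addition–elimination (the classical amine-mediated 3(2H)-furanone synthesis), leaving C8 and C10 untouched.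

**Step 8**
Reactants: 14 (R)-5-{(Z)-1-[(tert-butyldimethylsilyl)oxy]-4-hydroxybut-2-en-2-yl}-2-{(S)-2-hydroxy-3-[(triethylsilyl)oxy]propyl}-2-methylfuran-3(2H)-one
Product: 15 (R)-5-{(Z)-1-[(tert-butyldimethylsilyl)oxy]-4-[(triethylsilyl)oxy]but-2-en-2-yl}-2-{(S)-2,3-bis[(triethylsilyl)oxy]propyl}-2-methylfuran-3(2H)-one
Conditions: Et3SiCl (2.5 equiv), imidazole, DMF, 0 °C → rt
Reagents that add atoms: chlorotriethylsilane, CC[Si](CC)(CC)Cl
Why: Exhaustive silylation of the primary allylic (C6) and secondary (C8) hydroxyls; no stereocentre is affected.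

**Step 9**
Reactants: 15 (R)-5-{(Z)-1-[(tert-butyldimethylsilyl)oxy]-4-[(triethylsilyl)oxy]but-2-en-2-yl}-2-{(S)-2,3-bis[(triethylsilyl)oxy]propyl}-2-methylfuran-3(2H)-one
Product: 17 (S)-3-[(R)-5-{(Z)-1-[(tert-butyldimethylsilyl)oxy]-4-oxobut-2-en-2-yl}-2-methyl-3-oxo-2,3-dihydrofuran-2-yl]-2-[(triethylsilyl)oxy]propanal, via primary diol 16 (not isolated)
Conditions: (COCl)2 (5 equiv), DMSO (10 equiv), CH2Cl2, −78 → −35 °C; then Et3N (15 equiv), −78 → 0 °C
Reagents that add atoms: none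
Why: Swern oxidation run as an oxidative desilylation: the activated-DMSO/HCl medium cleaves only the two unhindered primary triethylsilyl ethers and oxidises the liberated alcohols to aldehydes, while the secondary triethylsilyl and the tert-butyldimethylsilyl ethers survive and the low temperature preserves the α-silyloxy centre (C8) and the Z-enal.

**Step 10**
Reactants: 17 (S)-3-[(R)-5-{(Z)-1-[(tert-butyldimethylsilyl)oxy]-4-oxobut-2-en-2-yl}-2-methyl-3-oxo-2,3-dihydrofuran-2-yl]-2-[(triethylsilyl)oxy]propanal, 18 methyl acrylate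
Product: 19 methyl (4S)-5-[(R)-5-{(Z)-1-[(tert-butyldimethylsilyl)oxy]-4-oxobut-2-en-2-yl}-2-methyl-3-oxo-2,3-dihydrofuran-2-yl]-3-hydroxy-2-methylidene-4-[(triethylsilyl)oxy]pentanoate (both C3 epimers)
Conditions: 18 (10 equiv, neat), DABCO (1 equiv), MeOH (2 equiv), rt, 48–72 h
Reagents that add atoms: none
Why: Morita–Baylis–Hillman reaction in which the DABCO–acrylate zwitterion adds only to the inductively activated α-silyloxy aliphatic aldehyde, the β,β-disubstituted conjugated enal being inert; the new carbinol (C7) forms as a mixture that is irrelevant because it becomes sp2 in step 11.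

**Step 11**
Reactants: 19 methyl (4S)-5-[(R)-5-{(Z)-1-[(tert-butyldimethylsilyl)oxy]-4-oxobut-2-en-2-yl}-2-methyl-3-oxo-2,3-dihydrofuran-2-yl]-3-hydroxy-2-methylidene-4-[(triethylsilyl)oxy]pentanoate
Product: 21 methyl (2Z,4S)-2-(bromomethyl)-5-[(R)-5-{(Z)-1-[(tert-butyldimethylsilyl)oxy]-4-oxobut-2-en-2-yl}-2-methyl-3-oxo-2,3-dihydrofuran-2-yl]-4-[(triethylsilyl)oxy]pent-2-enoate, via allylic mesylate 20 (not isolated)
Conditions: MsCl, Et3N, CH2Cl2, −20 °C; then LiBr (5 equiv), acetone, 0 °C → rt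
Reagents that add atoms: lithium bromide, [Li+].[Br-]
Why: Mesylation followed by SN2′ displacement with bromide (allylic transposition of a Morita–Baylis–Hillman adduct) gives the conjugated, thermodynamically preferred (Z)-2-(bromomethyl)enoate without electrophilic bromine; C8 is untouched.

**Step 12**
Reactants: 21 methyl (2Z,4S)-2-(bromomethyl)-5-[(R)-5-{(Z)-1-[(tert-butyldimethylsilyl)oxy]-4-oxobut-2-en-2-yl}-2-methyl-3-oxo-2,3-dihydrofuran-2-yl]-4-[(triethylsilyl)oxy]pent-2-enoate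
Product: 24 (4Z,6R,7S,8S,10R)-15-[(tert-butyldimethylsilyl)oxy]-1-oxo-8-[(triethylsilyl)oxy]-3,10-epoxygermacra-2,4,11(13)-trien-12,6-olide, via dichlorochromium allyl species 22 (not isolated), via dichlorochromium alkoxide 23 (not isolated)
Conditions: CrCl2 (6 equiv), THF–DMF (4:1), 21 added by syringe pump over 10 h (final 0.002 M), rt; then 45 °C, 2 h; aq NH4Cl
Reagents that add atoms: none
Why: Intramolecular Nozaki–Hiyama allylation (chromium-mediated Barbier reaction) with in-flask lactonisation: the σ-allylchromium species adds through its γ-carbon (C7) to the aldehyde in a closed six-membered transition state to close the ten-membered carbocycle and the trivalent-chromium alkoxide then acylates itself on the neighbouring methyl ester to close the γ-lactone; allylic 1,3-strain keeps H8 in the plane of the allyl unit and the tether holds C9 on the attacking face, so the C6–C7 bond forms anti to the C8–O bond, and the short Z-enal–furanone tether is expected to favour H6 and H7 anti (trans-lactone).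

**Step 13**
Reactants: 24 (4Z,6R,7S,8S,10R)-15-[(tert-butyldimethylsilyl)oxy]-1-oxo-8-[(triethylsilyl)oxy]-3,10-epoxygermacra-2,4,11(13)-trien-12,6-olide
Product: 25 (4Z,6R,7R,8S,10R)-8,15-dihydroxy-1-oxo-3,10-epoxygermacra-2,4,11(13)-trien-12,6-olide
Conditions: HF·pyridine, pyridine, THF, 0 °C → rt
Reagents that add atoms: none
Why: Buffered fluoride desilylation removes both silyl ethers without opening the lactone or touching the furanone; the change from 7S to 7R is a priority change only.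

**Step 14**
Reactants: 25 (4Z,6R,7R,8S,10R)-8,15-dihydroxy-1-oxo-3,10-epoxygermacra-2,4,11(13)-trien-12,6-olide
Product: 26 (4Z,6R,7R,8S,10R)-15-acetoxy-8-hydroxy-1-oxo-3,10-epoxygermacra-2,4,11(13)-trien-12,6-olide
Conditions: AcCl (1.1 equiv), 2,4,6-collidine, CH2Cl2, −78 °C
Reagents that add atoms: acetyl chloride, CC(=O)Cl
Why: Chemoselective acylation: at −78 °C the unhindered primary allylic hydroxyl (C15) is acetylated much faster than the hindered secondary C8 hydroxyl.

**Step 15**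
Reactants: 26 (4Z,6R,7R,8S,10R)-15-acetoxy-8-hydroxy-1-oxo-3,10-epoxygermacra-2,4,11(13)-trien-12,6-olide, 27 angelic acid [(Z)-2-methylbut-2-enoic acid]
Product: 28 (4Z,6R,7R,8S,10R)-15-acetoxy-8-[(Z)-2-methylbut-2-enoyloxy]-1-oxo-3,10-epoxygermacra-2,4,11(13)-trien-12,6-olide (CNP0122132.1)
Conditions: 27 (3 equiv), 2,4,6-trichlorobenzoyl chloride (3 equiv), Et3N (6 equiv), toluene, rt, 2 h; then 26, toluene, 75 °C
Reagents that add atoms: none
Why: Yamaguchi-type esterification through the preformed mixed anhydride without DMAP transfers the angeloyl group thermally, avoiding the nucleophilic-catalyst pathway that isomerises angelate to tiglate, and O-acylation leaves C8 unchanged.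

**Compound list**
1 | but-2-yne-1,4-diol | OCC#CCO | starting material
2 | 4-[(tert-butyldimethylsilyl)oxy]but-2-yn-1-ol | CC(C)(C)[Si](C)(C)OCC#CCO | intermediate
3 | sodium 3-{[(tert-butyldimethylsilyl)oxy]methyl}-2,2-bis(2-methoxyethoxy)-2,5-dihydro-1,2-oxaluminol-2-uide (cyclic vinylalanate) | [Na+].COCCO[Al-]1(OCCOC)OC/C=C1/CO[Si](C)(C)C(C)(C)C | intermediate
4 | (Z)-4-[(tert-butyldimethylsilyl)oxy]-3-iodobut-2-en-1-ol | OC/C=C(/CO[Si](C)(C)C(C)(C)C)I | intermediate
5 | (E)-3-{[(tert-butyldimethylsilyl)oxy]methyl}pent-2-en-4-yn-1-ol (ethynyl cis to CH2OH) | OC/C=C(/CO[Si](C)(C)C(C)(C)C)C#C | intermediate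
6 | (S)-5-(hydroxymethyl)dihydrofuran-2(3H)-one | OC[C@@H]1CCC(=O)O1 | starting material
7 | (S)-5-{[(triethylsilyl)oxy]methyl}dihydrofuran-2(3H)-one | CC[Si](CC)(CC)OC[C@@H]1CCC(=O)O1 | intermediate
8 | lithium (S)-5-{[(triethylsilyl)oxy]methyl}-4,5-dihydrofuran-2-olate | [Li]OC1=CC[C@@H](CO[Si](CC)(CC)CC)O1 | intermediate
9 | (3R,5S)-3-methyl-5-{[(triethylsilyl)oxy]methyl}dihydrofuran-2(3H)-one (major trans epimer drawn) | C[C@@H]1C[C@@H](CO[Si](CC)(CC)CC)OC1=O | intermediate
10 | potassium (S)-3-methyl-5-{[(triethylsilyl)oxy]methyl}-4,5-dihydrofuran-2-olate | [K]OC1=C(C)C[C@@H](CO[Si](CC)(CC)CC)O1 | intermediate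
11 | (3R,5S)-3-hydroxy-3-methyl-5-{[(triethylsilyl)oxy]methyl}dihydrofuran-2(3H)-one (OH trans to the side chain) | C[C@@]1(O)C[C@@H](CO[Si](CC)(CC)CC)OC1=O | intermediate
12 | dilithium salt of 5 (lithium alkoxide, lithium acetylide) | [Li]OC/C=C(/CO[Si](C)(C)C(C)(C)C)C#C[Li] | intermediate
13 | (2S,4R,8E)-8-{[(tert-butyldimethylsilyl)oxy]methyl}-2,4,10-trihydroxy-4-methyl-1-[(triethylsilyl)oxy]dec-8-en-6-yn-5-one (open form of the lactol) | OC/C=C(/CO[Si](C)(C)C(C)(C)C)C#CC(=O)[C@@](C)(C[C@H](O)CO[Si](CC)(CC)CC)O | intermediate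
14 | (R)-5-{(Z)-1-[(tert-butyldimethylsilyl)oxy]-4-hydroxybut-2-en-2-yl}-2-{(S)-2-hydroxy-3-[(triethylsilyl)oxy]propyl}-2-methylfuran-3(2H)-one | OC/C=C(/CO[Si](C)(C)C(C)(C)C)C1=CC(=O)[C@@](C)(C[C@H](O)CO[Si](CC)(CC)CC)O1 | intermediate
15 | (R)-5-{(Z)-1-[(tert-butyldimethylsilyl)oxy]-4-[(triethylsilyl)oxy]but-2-en-2-yl}-2-{(S)-2,3-bis[(triethylsilyl)oxy]propyl}-2-methylfuran-3(2H)-one | CC[Si](CC)(CC)OC/C=C(/CO[Si](C)(C)C(C)(C)C)C1=CC(=O)[C@@](C)(C[C@H](O[Si](CC)(CC)CC)CO[Si](CC)(CC)CC)O1 | intermediate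
16 | (R)-5-{(Z)-1-[(tert-butyldimethylsilyl)oxy]-4-hydroxybut-2-en-2-yl}-2-{(S)-3-hydroxy-2-[(triethylsilyl)oxy]propyl}-2-methylfuran-3(2H)-one | OC/C=C(/CO[Si](C)(C)C(C)(C)C)C1=CC(=O)[C@@](C)(C[C@H](O[Si](CC)(CC)CC)CO)O1 | intermediate
17 | (S)-3-[(R)-5-{(Z)-1-[(tert-butyldimethylsilyl)oxy]-4-oxobut-2-en-2-yl}-2-methyl-3-oxo-2,3-dihydrofuran-2-yl]-2-[(triethylsilyl)oxy]propanal | O=C/C=C(/CO[Si](C)(C)C(C)(C)C)C1=CC(=O)[C@@](C)(C[C@H](O[Si](CC)(CC)CC)C=O)O1 | intermediate
18 | methyl acrylate | C=CC(=O)OC | starting material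
19 | methyl (4S)-5-[(R)-5-{(Z)-1-[(tert-butyldimethylsilyl)oxy]-4-oxobut-2-en-2-yl}-2-methyl-3-oxo-2,3-dihydrofuran-2-yl]-3-hydroxy-2-methylidene-4-[(triethylsilyl)oxy]pentanoate (both C3 epimers) | O=C/C=C(/CO[Si](C)(C)C(C)(C)C)C1=CC(=O)[C@@](C)(C[C@H](O[Si](CC)(CC)CC)C(O)C(=C)C(=O)OC)O1 | intermediate
20 | methyl (4S)-5-[(R)-5-{(Z)-1-[(tert-butyldimethylsilyl)oxy]-4-oxobut-2-en-2-yl}-2-methyl-3-oxo-2,3-dihydrofuran-2-yl]-2-methylidene-3-[(methylsulfonyl)oxy]-4-[(triethylsilyl)oxy]pentanoate (both C3 epimers) | O=C/C=C(/CO[Si](C)(C)C(C)(C)C)C1=CC(=O)[C@@](C)(C[C@H](O[Si](CC)(CC)CC)C(OS(C)(=O)=O)C(=C)C(=O)OC)O1 | intermediate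
21 | methyl (2Z,4S)-2-(bromomethyl)-5-[(R)-5-{(Z)-1-[(tert-butyldimethylsilyl)oxy]-4-oxobut-2-en-2-yl}-2-methyl-3-oxo-2,3-dihydrofuran-2-yl]-4-[(triethylsilyl)oxy]pent-2-enoate | O=C/C=C(/CO[Si](C)(C)C(C)(C)C)C1=CC(=O)[C@@](C)(C[C@H](O[Si](CC)(CC)CC)/C=C(\CBr)C(=O)OC)O1 | intermediate
22 | dichlorochromium allyl species from 21 (CrCl2 unit in place of Br) | O=C/C=C(/CO[Si](C)(C)C(C)(C)C)C1=CC(=O)[C@@](C)(C[C@H](O[Si](CC)(CC)CC)/C=C(\C[Cr](Cl)Cl)C(=O)OC)O1 | intermediate
23 | dichlorochromium alkoxide of the ring-closed hydroxy ester (ten-membered carbocycle formed, C6–O–CrCl2, methyl ester still open; configuration as in 24) | COC(=O)C(=C)[C@H]1[C@H](O[Cr](Cl)Cl)/C=C(/CO[Si](C)(C)C(C)(C)C)C2=CC(=O)[C@@](C)(C[C@@H]1O[Si](CC)(CC)CC)O2 | intermediate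
24 | (4Z,6R,7S,8S,10R)-15-[(tert-butyldimethylsilyl)oxy]-1-oxo-8-[(triethylsilyl)oxy]-3,10-epoxygermacra-2,4,11(13)-trien-12,6-olide (same spatial arrangement as 28; 7S by priority only) | C=C1C(=O)O[C@@H]2/C=C(/CO[Si](C)(C)C(C)(C)C)C3=CC(=O)[C@@](C)(C[C@H](O[Si](CC)(CC)CC)[C@@H]12)O3 | intermediate
25 | (4Z,6R,7R,8S,10R)-8,15-dihydroxy-1-oxo-3,10-epoxygermacra-2,4,11(13)-trien-12,6-olide | C=C1C(=O)O[C@@H]2/C=C(/CO)C3=CC(=O)[C@@](C)(C[C@H](O)[C@@H]12)O3 | intermediate
26 | (4Z,6R,7R,8S,10R)-15-acetoxy-8-hydroxy-1-oxo-3,10-epoxygermacra-2,4,11(13)-trien-12,6-olide | C=C1C(=O)O[C@@H]2/C=C(/COC(C)=O)C3=CC(=O)[C@@](C)(C[C@H](O)[C@@H]12)O3 | intermediate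
27 | angelic acid, (Z)-2-methylbut-2-enoic acid | C/C=C(/C)C(=O)O | starting material
28 | (4Z,6R,7R,8S,10R)-15-acetoxy-8-[(Z)-2-methylbut-2-enoyloxy]-1-oxo-3,10-epoxygermacra-2,4,11(13)-trien-12,6-olide | C=C1C(=O)O[C@@H]2/C=C(/COC(C)=O)C3=CC(=O)[C@@](C)(C[C@H](OC(=O)/C(C)=C\C)[C@@H]12)O3 | target

**Step count and risk**
Total steps: 15. Longest linear sequence: 12 steps (steps 4–15 from lactone 6; the branch from diol 1, steps 1–3 then 7–15, is also 12).

Most likely to fail, step 12 (ring closure). Risks are the strain of closing a ten-membered ring across the rigid furanone, competing five-membered addition to the furanone carbonyl, and above all the C6/C7 relationship, because open-chain 2-(alkoxycarbonyl)allyl metal reagents intrinsically prefer the syn adduct (cis-lactone). The fallback locks the allyl unit in a butenolide and sets out from 19. Aqueous acetic acid in THF removes the secondary triethylsilyl group to give the dihydroxy ester F1. Catalytic camphorsulfonic acid in CH2Cl2 lactonises the C8 hydroxyl onto the methyl ester to give the α-methylene-β-hydroxy-γ-lactone F2. PBr3 in Et2O at −10 °C transposes it to the 3-(bromomethyl)butenolide F3. CrCl2 under the same high dilution then closes the carbocycle: the allyl geometry is fixed (C8 trans to the CH2–Cr carbon, chair transition state, anti C6/C7) and C6 must add to the ring face anti to the C8 side chain, giving the macrocyclic 6-hydroxy-8,12-olide F4. Catalytic DBU in CH2Cl2 translactonises to the 8-hydroxy-6,12-olide F5, and HF·pyridine brings the route back at 25.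

Second, step 10 (Morita–Baylis–Hillman on the dialdehyde). Risks are days of exposure of the Z-enal and the α-silyloxy aldehyde to a nucleophilic amine and incomplete discrimination between the two aldehydes. The fallback sets out from 17. A kinetic aldol with the lithium enolate of methyl 3-(dimethylamino)propanoate (LiN(iPr)2, THF, −78 °C, 1.0 equiv, minutes) goes to the more electrophilic aliphatic aldehyde and gives the β-hydroxy α-(dimethylaminomethyl) ester F6. mCPBA (1 equiv, CH2Cl2, −20 °C → rt) forms the N-oxide, which undergoes Cope elimination to the α-methylene ester, returning at 19.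

Third, step 9 (double oxidative desilylation). Risks are conversion of the allylic silyl ether into an allylic chloride, partial loss of the secondary triethylsilyl group and epimerisation at C8. The fallback separates the two oxidations and sets out from 14. MnO2 in CH2Cl2 oxidises only the allylic C6 hydroxyl to the hydroxy enal F7. Et3SiCl/imidazole gives the bis(triethylsilyl) ether F8. HF·pyridine buffered with pyridine (THF, 0 °C) cleaves only the primary triethylsilyl ether to the primary alcohol F9. Dess–Martin periodinane with NaHCO3 returns the route at 17.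

**Further compounds**
F1 | step 12 | methyl (4S)-5-[(R)-5-{(Z)-1-[(tert-butyldimethylsilyl)oxy]-4-oxobut-2-en-2-yl}-2-methyl-3-oxo-2,3-dihydrofuran-2-yl]-3,4-dihydroxy-2-methylidenepentanoate (both C3 epimers) | O=C/C=C(/CO[Si](C)(C)C(C)(C)C)C1=CC(=O)[C@@](C)(C[C@H](O)C(O)C(=C)C(=O)OC)O1
F2 | step 12 | (2Z)-4-[(tert-butyldimethylsilyl)oxy]-3-[(5R)-5-{[(2S)-3-hydroxy-4-methylidene-5-oxooxolan-2-yl]methyl}-5-methyl-4-oxo-4,5-dihydrofuran-2-yl]but-2-enal (both carbinol epimers) | O=C/C=C(/CO[Si](C)(C)C(C)(C)C)C1=CC(=O)[C@@](C)(C[C@@H]2OC(=O)C(=C)C2O)O1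
F3 | step 12 | (2Z)-3-[(5R)-5-{[(2S)-4-(bromomethyl)-5-oxo-2,5-dihydrofuran-2-yl]methyl}-5-methyl-4-oxo-4,5-dihydrofuran-2-yl]-4-[(tert-butyldimethylsilyl)oxy]but-2-enal | O=C/C=C(/CO[Si](C)(C)C(C)(C)C)C1=CC(=O)[C@@](C)(C[C@@H]2OC(=O)C(CBr)=C2)O1
F4 | step 12 | (4Z,6R,7S,8S,10R)-15-[(tert-butyldimethylsilyl)oxy]-6-hydroxy-1-oxo-3,10-epoxygermacra-2,4,11(13)-trien-12,8-olide | O[C@@H]1/C=C(/CO[Si](C)(C)C(C)(C)C)C2=CC(=O)[C@@](C)(C[C@@H]3OC(=O)C(=C)[C@@H]13)O2
F5 | step 12 | (4Z,6R,7R,8S,10R)-15-[(tert-butyldimethylsilyl)oxy]-8-hydroxy-1-oxo-3,10-epoxygermacra-2,4,11(13)-trien-12,6-olide | C=C1C(=O)O[C@@H]2/C=C(/CO[Si](C)(C)C(C)(C)C)C3=CC(=O)[C@@](C)(C[C@H](O)[C@@H]12)O3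
F6 | step 10 | methyl (4S)-5-[(R)-5-{(Z)-1-[(tert-butyldimethylsilyl)oxy]-4-oxobut-2-en-2-yl}-2-methyl-3-oxo-2,3-dihydrofuran-2-yl]-2-[(dimethylamino)methyl]-3-hydroxy-4-[(triethylsilyl)oxy]pentanoate (mixture at C2 and C3) | O=C/C=C(/CO[Si](C)(C)C(C)(C)C)C1=CC(=O)[C@@](C)(C[C@H](O[Si](CC)(CC)CC)C(O)C(CN(C)C)C(=O)OC)O1
F7 | step 9 | (Z)-4-[(tert-butyldimethylsilyl)oxy]-3-[(R)-5-{(S)-2-hydroxy-3-[(triethylsilyl)oxy]propyl}-5-methyl-4-oxo-4,5-dihydrofuran-2-yl]but-2-enal | O=C/C=C(/CO[Si](C)(C)C(C)(C)C)C1=CC(=O)[C@@](C)(C[C@H](O)CO[Si](CC)(CC)CC)O1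
F8 | step 9 | (Z)-3-[(R)-5-{(S)-2,3-bis[(triethylsilyl)oxy]propyl}-5-methyl-4-oxo-4,5-dihydrofuran-2-yl]-4-[(tert-butyldimethylsilyl)oxy]but-2-enal | O=C/C=C(/CO[Si](C)(C)C(C)(C)C)C1=CC(=O)[C@@](C)(C[C@H](O[Si](CC)(CC)CC)CO[Si](CC)(CC)CC)O1
F9 | step 9 | (Z)-4-[(tert-butyldimethylsilyl)oxy]-3-[(R)-5-{(S)-3-hydroxy-2-[(triethylsilyl)oxy]propyl}-5-methyl-4-oxo-4,5-dihydrofuran-2-yl]but-2-enal | O=C/C=C(/CO[Si](C)(C)C(C)(C)C)C1=CC(=O)[C@@](C)(C[C@H](O[Si](CC)(CC)CC)CO)O1
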